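**Plan**

- Retrosynthesis: the phenol ring of the target is first taken back one dehydrogenation level to a 4-substituted cyclohex-2-enone. Ring bonds C1–C6 and C2–C3 are then cut (C1 carries the propanoate chain, C4 the oxygen), giving an aldehyde ester and methyl vinyl ketone.
- Enabling feature: in the para-disubstituted benzene ring, C1 and C2 are the alpha and formyl carbons of pentacosyl 5-oxopentanoate. C3, C4, C5 and C6 are the CH3, C=O, CH and CH2 carbons of methyl vinyl ketone, whose oxygen becomes the phenol oxygen, so the 1,4 pattern follows from the annulation itself.
- The aldehyde carbon is traced to the free carboxyl group of a glutarate half ester, and the ester C–O bond to glutaric anhydride plus pentacosan-1-ol.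
- Forward order: ester chain first (anhydride opening, acid to alcohol, alcohol to aldehyde), then the only ring by Michael addition and aldol condensation, then aromatisation.
- Stereochemistry: the target is achiral. The single ring stereocentre created in the annulation is racemic and is erased when the ring becomes aromatic.

Key step: step 4

Remark: all pentacosyl esters are expected to be waxy solids, so every step is planned at 0 °C or above in THF, toluene, CH2Cl2 or DMSO. Compounds 1, 2 and 6 are taken as commercial.

**Step 1**
Reactants: 1 glutaric anhydride (oxane-2,6-dione); 2 pentacosan-1-ol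
Product: 3 5-oxo-5-(pentacosyloxy)pentanoic acid (monopentacosyl glutarate)
Conditions: 1 (1.2 equiv), 4-(dimethylamino)pyridine (DMAP, 10 mol %), toluene, 90 °C; dilute HCl wash, crystallisation
Reagents that add atoms: none
Why: DMAP-catalysed alcoholysis of a cyclic anhydride (nucleophilic acyl substitution) should stop at the half ester, because the carboxylic acid released is no acylating agent and the two anhydride carbonyls are equivalent.

**Step 2**
Reactants: 3 5-oxo-5-(pentacosyloxy)pentanoic acid
Product: 4 pentacosyl 5-hydroxypentanoate
Conditions: BH3·SMe2 (1.3 equiv), THF, 0 °C to rt; MeOH quench at 0 °C, evaporation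
Reagents that add atoms: none
Why: Chemoselective borane reduction of a carboxylic acid beside an ester: the acid is converted quickly into an acyloxyborane that takes up hydride readily, whereas the alkyl ester reacts only slowly with BH3 at this temperature.

**Step 3**
Reactants: 4 pentacosyl 5-hydroxypentanoate
Product: 5 pentacosyl 5-oxopentanoate
Conditions: PhI(OAc)2 (1.1 equiv), TEMPO (2,2,6,6-tetramethylpiperidin-1-oxyl, 10 mol %), CH2Cl2, rt
Reagents that add atoms: none
Why: The oxoammonium-mediated TEMPO/PhI(OAc)2 oxidation should take the primary alcohol to the aldehyde without over-oxidation in dry CH2Cl2, at room temperature where the substrate dissolves and under nearly neutral conditions that should not drive the delta-hydroxy ester to lactonise.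

**Step 4**
Reactants: 5 pentacosyl 5-oxopentanoate; 6 methyl vinyl ketone (but-3-en-2-one)
Product: 10 pentacosyl 3-(4-oxocyclohex-2-en-1-yl)propanoate (racemic), via pentacosyl (4E)-5-(diethylamino)pent-4-enoate 7 (not isolated), via pentacosyl 4-formyl-7-oxooctanoate 8 (not isolated), via pentacosyl 3-(2-hydroxy-4-oxocyclohexyl)propanoate 9 (not isolated)
Conditions: 6 (1.5 equiv), Et2NH (30 mol %), THF, 40 °C; evaporate; TsOH·H2O (40 mol %), toluene, reflux (Dean–Stark)
Reagents that add atoms: none
Why: Et2NH condenses reversibly with the formyl group of 5 to enamine 7, whose nucleophilic carbon (C4 of the pentanoate) adds to the terminal CH2 of 6; hydrolysis of the resulting iminium returns the amine and gives keto aldehyde 8, which forms ring bond C1–C6. After removal of excess 6 and amine, TsOH enolises the methyl ketone towards its CH3 group and this enol attacks the formyl carbon in a 6-(enolendo)-exo-trig aldol closure to 9 (ring bond C2–C3), which loses water to the conjugated enone 10. The closest known reaction type is the secondary-amine-catalysed Michael addition of unbranched aldehydes to vinyl ketones followed by cyclodehydration to 4-substituted cyclohex-2-enones, a Robinson-type annulation. The one new stereocentre (ring C1) is formed without control as a racemate, which does not matter because it becomes an sp2 carbon in step 5. The step needs mono-alkylation at the aldehyde alpha carbon and a single aldol regiochemistry: only the aldehyde can form an enamine (the ester alpha carbon cannot), and every other enol and carbonyl pairing within 8 would close a four-membered ring, so the chain ends up 1,4 to the ketone oxygen. Acid in place of hydroxide for the cyclisation keeps the pentacosyl ester intact.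

**Step 5**
Reactants: 10 pentacosyl 3-(4-oxocyclohex-2-en-1-yl)propanoate
Product: 12 pentacosyl 3-(4-hydroxyphenyl)propanoate, via pentacosyl 3-(4-oxocyclohexa-2,5-dien-1-yl)propanoate 11 (not isolated)
Conditions: Pd(OCOCF3)2 (5 mol %), 2-(dimethylamino)pyridine (10 mol %), TsOH·H2O (20 mol %), O2 (1 atm), DMSO, 80 °C
Reagents that add atoms: none
Why: Palladium-catalysed aerobic dehydrogenation of a cyclohexenone: a divalent palladium enolate forms at C5, beta-hydride elimination from C6 gives the cross-conjugated dienone 11, which still carries a hydrogen at C1 and should therefore tautomerise irreversibly to the phenol, while O2 returns the palladium hydride to the active catalyst; the saturated ester and the alkyl chain offer no comparably activated C–H bond.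

**Compound list**

1 | glutaric anhydride (oxane-2,6-dione) | O=C1CCCC(=O)O1 | starting material
2 | pentacosan-1-ol | CCCCCCCCCCCCCCCCCCCCCCCCCO | starting material
3 | 5-oxo-5-(pentacosyloxy)pentanoic acid | CCCCCCCCCCCCCCCCCCCCCCCCCOC(=O)CCCC(=O)O | intermediate
4 | pentacosyl 5-hydroxypentanoate | CCCCCCCCCCCCCCCCCCCCCCCCCOC(=O)CCCCO | intermediate
5 | pentacosyl 5-oxopentanoate | CCCCCCCCCCCCCCCCCCCCCCCCCOC(=O)CCCC=O | intermediate
6 | methyl vinyl ketone (but-3-en-2-one) | CC(=O)C=C | starting material
7 | pentacosyl (4E)-5-(diethylamino)pent-4-enoate | CCCCCCCCCCCCCCCCCCCCCCCCCOC(=O)CC/C=C/N(CC)CC | intermediate (not isolated)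
8 | pentacosyl 4-formyl-7-oxooctanoate (racemic) | CCCCCCCCCCCCCCCCCCCCCCCCCOC(=O)CCC(C=O)CCC(C)=O | intermediate (not isolated)
9 | pentacosyl 3-(2-hydroxy-4-oxocyclohexyl)propanoate (racemic, mixture of diastereomers) | CCCCCCCCCCCCCCCCCCCCCCCCCOC(=O)CCC1CCC(=O)CC1O | intermediate (not isolated)
10 | pentacosyl 3-(4-oxocyclohex-2-en-1-yl)propanoate (racemic) | CCCCCCCCCCCCCCCCCCCCCCCCCOC(=O)CCC1CCC(=O)C=C1 | intermediate
11 | pentacosyl 3-(4-oxocyclohexa-2,5-dien-1-yl)propanoate | CCCCCCCCCCCCCCCCCCCCCCCCCOC(=O)CCC1C=CC(=O)C=C1 | intermediate (not isolated)
12 | pentacosyl 3-(4-hydroxyphenyl)propanoate | CCCCCCCCCCCCCCCCCCCCCCCCCOC(=O)CCc1ccc(O)cc1 | target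

Total step count: 5
Longest linear sequence: 5 steps (2 to 3 to 4 to 5 to 10 to 12)

**Steps most likely to fail**

1. Step 4. The aldehyde may condense with itself through its own enamine, the Michael adduct may add a second molecule of 6, 6 may oligomerise under amine catalysis, and the cyclodehydration may stall at the aldol stage. The fallback makes the enamine stoichiometrically and isolates it before any enone is present (Stork enamine annulation). It sets out from 5. Piperidine and 4 Å molecular sieves in toluene at room temperature should give pentacosyl (4E)-5-(piperidin-1-yl)pent-4-enoate F1, freed of excess amine by evaporation. Addition of 6 in toluene at room temperature should then give the cycloadduct pentacosyl 3-[6-methyl-2-(piperidin-1-yl)-3,4-dihydro-2H-pyran-3-yl]propanoate F2 (not isolated). Heating with aqueous AcOH/NaOAc should hydrolyse F2 to 8 and close the ring, so the route is rejoined at 10.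

2. Step 5. The waxy substrate may mix poorly with DMSO, and palladium may precipitate as the zerovalent metal before conversion is complete, leaving enone behind. The fallback replaces catalytic dehydrogenation by halogenation and elimination and sets out from 10. CuBr2 (2 equiv) and LiBr in refluxing MeCN should brominate the alpha' position to pentacosyl 3-(5-bromo-4-oxocyclohex-2-en-1-yl)propanoate F3 (not isolated). F3 should lose HBr under the same conditions and so come back to the route at dienone 11, which tautomerises to 12.

3. Step 2. Excess borane may begin to reduce the ester, and the delta-hydroxy ester may lactonise with loss of pentacosan-1-ol during quench, concentration or the following oxidation. The fallback reaches the aldehyde oxidation level by reduction of an acyl chloride, so that no hydroxy ester is formed, and sets out from 3. (COCl)2 with catalytic DMF in CH2Cl2 at room temperature should give pentacosyl 5-chloro-5-oxopentanoate F4. Rosenmund reduction (H2 at 1 atm, Pd/BaSO4, 2,6-lutidine, THF, rt) should then give the aldehyde, coming back to the route at 5.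

**Further compounds**

F1 | step 4 | pentacosyl (4E)-5-(piperidin-1-yl)pent-4-enoate | CCCCCCCCCCCCCCCCCCCCCCCCCOC(=O)CC/C=C/N1CCCCC1
F2 | step 4 | pentacosyl 3-[6-methyl-2-(piperidin-1-yl)-3,4-dihydro-2H-pyran-3-yl]propanoate (racemic, mixture of diastereomers) | CCCCCCCCCCCCCCCCCCCCCCCCCOC(=O)CCC1CC=C(C)OC1N1CCCCC1
F3 | step 5 | pentacosyl 3-(5-bromo-4-oxocyclohex-2-en-1-yl)propanoate (racemic, mixture of diastereomers) | CCCCCCCCCCCCCCCCCCCCCCCCCOC(=O)CCC1CC(Br)C(=O)C=C1
F4 | step 2 | pentacosyl 5-chloro-5-oxopentanoate | CCCCCCCCCCCCCCCCCCCCCCCCCOC(=O)CCCC(=O)Cl
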